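## Retrosynthetic overview

1. The axial C2 acetate comes from a C2 ketone (hydride from the open face, acetylation in the same flask); the ketone comes from the C2-epimeric, equatorial alcohol of the bicyclic core.
2. Both rings are disconnected at once: C4–C5 (ring A, formed first) and C9–C10 (ring B, formed second) lead back to an acyclic (E,E,E)-tetraene whose only stereocentre, the C2 carbinol, steers the chair–chair fold.
3. The tetraene is cut at C1–C2: the carbinol carbon is used as an α-oxygenated carbanion (sparteine-controlled lithiated carbamate of isoprenol) and C1 as the carbon of an allylboronate; a 1,2-metalate shift joins them.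
4. The allylboronate comes from (E,E)-farnesyl acetate by allylic oxidation of the terminal (E)-methyl, bromination and borylation.

Assumption: positions are cited with labdane numbering (C1–C20); the SMILES is read as the ent-labdane (2S,5R,9R,10R) with the C2 acetate axial, cis to the C10 methyl.

## Route

Step 1
Reactants: 1 3-methylbut-3-en-1-ol (isoprenol)
Product: 2 3-methylbut-3-en-1-yl N,N-diisopropylcarbamate
Conditions: NaH, i-Pr2NCOCl, THF, 0 °C to reflux
Reagents that add atoms: N,N-diisopropylcarbamoyl chloride, CC(C)N(C(C)C)C(Cl)=O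
Why: O-carbamoylation of the sodium alkoxide (acyl substitution) installs the N,N-diisopropylcarbamoyl group that later directs and stabilises α-lithiation; no stereocentre is formed.

Step 2
Reactants: 3 (2E,6E)-3,7,11-trimethyldodeca-2,6,10-trien-1-yl acetate ((E,E)-farnesyl acetate)
Product: 4 (2E,6E,10E)-12-hydroxy-3,7,11-trimethyldodeca-2,6,10-trien-1-yl acetate
Conditions: SeO2 (0.1 equiv), t-BuOOH (3 equiv), salicylic acid (0.1 equiv), CH2Cl2, rt
Reagents that add atoms: tert-butyl hydroperoxide, CC(C)(C)OO (source of the new oxygen, passed on by catalytic SeO2, O=[Se]=O)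
Why: Sharpless-type SeO2/t-BuOOH allylic oxidation (ene reaction, then 2,3-sigmatropic shift) attacks the terminal, most electron-rich trisubstituted alkene at its (E)-methyl group, giving the primary (E)-allylic alcohol with the inner alkenes and the allylic acetate untouched; no stereocentre is formed.

Step 3
Reactants: 4 (2E,6E,10E)-12-hydroxy-3,7,11-trimethyldodeca-2,6,10-trien-1-yl acetate
Product: 5 (2E,6E,10E)-12-bromo-3,7,11-trimethyldodeca-2,6,10-trien-1-yl acetate
Conditions: CBr4, PPh3, CH2Cl2, 0 °C
Reagents that add atoms: tetrabromomethane, BrC(Br)(Br)Br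
Why: Appel bromination (SN2 at the primary allylic carbon through the alkoxyphosphonium salt) runs under neutral conditions without allylic transposition or loss of the (E) geometry.

Step 4
Reactants: 5 (2E,6E,10E)-12-bromo-3,7,11-trimethyldodeca-2,6,10-trien-1-yl acetate
Product: 6 (2E,6E,10E)-3,7,11-trimethyl-12-(4,4,5,5-tetramethyl-1,3,2-dioxaborolan-2-yl)dodeca-2,6,10-trien-1-yl acetate
Conditions: B2pin2, Pd2(dba)3 (tris(dibenzylideneacetone)dipalladium, 1 mol %), THF, rt
Reagents that add atoms: bis(pinacolato)diboron, CC1(C)OB(OC1(C)C)B1OC(C)(C)C(C)(C)O1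
Why: Miyaura-type borylation of an allylic halide: zerovalent palladium inserts into the primary allylic C–Br bond far faster than into the allylic acetate, and B–B transmetalation followed by C–B reductive elimination at the less hindered allyl terminus gives the linear (E)-allylboronate.

Step 5
Reactants: 2 3-methylbut-3-en-1-yl N,N-diisopropylcarbamate; 6 (2E,6E,10E)-3,7,11-trimethyl-12-(4,4,5,5-tetramethyl-1,3,2-dioxaborolan-2-yl)dodeca-2,6,10-trien-1-yl acetate
Product: 10 (2E,6E,10E,13R)-13-hydroxy-3,7,11,15-tetramethylhexadeca-2,6,10,15-tetraen-1-yl acetate, via lithiated carbamate 7 (not isolated), via boronate complex 8 (not isolated), via secondary boronic ester 9 (not isolated)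
Conditions: s-BuLi, (−)-sparteine, Et2O, −78 °C, 5 h; add 6, −78 °C; MgBr2·OEt2, −78 °C to 35 °C; then NaBO3·4H2O, THF/H2O, rt
Reagents that add atoms: sodium perborate, [Na+].[Na+].O[B-]1(O)OO[B-](O)(O)OO1 (hydroxyl oxygen)
Why: Hoppe–Aggarwal lithiation–borylation: s-BuLi/(−)-sparteine removes the pro-S proton next to oxygen to give the configurationally stable α-oxygenated carbanion 7 (the carbinol carbon, labdane C2, used with reversed polarity as a chiral carbenoid), the boron of 6 captures it with retention to give 8, 1,2-migration of the allyl group with inversion and loss of carbamate forges C1–C2 (two nucleophilic carbons joined) to give 9, and stereoretentive C–B oxidation leaves the (13R) alcohol.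

Step 6
Reactants: 10 (2E,6E,10E,13R)-13-hydroxy-3,7,11,15-tetramethylhexadeca-2,6,10,15-tetraen-1-yl acetate
Product: 11 (2R,5R,9R,10R)-2-hydroxylabda-7,13E-dien-15-yl acetate (ent-labdane core, trans-fused, 2-OH equatorial and trans to the C10 methyl)
Conditions: [N,N′-bis(3,5-di-tert-butylsalicylidene)-1,2-cyclohexanediaminato]cobalt (divalent cobalt, C36H52CoN2O2, 5 mol %), N-fluoro-2,4,6-trimethylpyridinium tetrafluoroborate, (Me2SiH)2O, (CF3)2CHOH, 0 °C
Reagents that add atoms: none
Why: Proposed new method: hydrogen-atom transfer from a cobalt hydride to the 1,1-disubstituted alkene (the only alkene reactive enough) gives the tertiary C4 radical, which closes ring A and then ring B by two 6-endo cyclisations through a chair–chair fold with the C2 hydroxyl equatorial (so 2R dictates 5R, 9R, 10R and the trans ring fusion), and oxidation of the C8 radical to the cation with loss of H-7 gives the 7,8-alkene while any 8(17)-isomer re-enters the cycle; the closest known reaction type is the cobalt–salen/silane/N-fluoropyridinium HAT-initiated radical–polar crossover bicyclisation of polyenes (arene-terminated, including precursors carrying an oxygenated stereocentre), here ended by elimination.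

Step 7
Reactants: 11 (2R,5R,9R,10R)-2-hydroxylabda-7,13E-dien-15-yl acetate
Product: 12 (5R,9R,10R)-2-oxolabda-7,13E-dien-15-yl acetate
Conditions: Dess–Martin periodinane, CH2Cl2, rt
Reagents that add atoms: none
Why: Dess–Martin oxidation of the secondary alcohol under near-neutral conditions gives the C2 ketone without touching the alkenes or the allylic acetate, and since C1 and C3 are methylenes no stereocentre can epimerise.

Step 8
Reactants: 12 (5R,9R,10R)-2-oxolabda-7,13E-dien-15-yl acetate
Product: 14 (2S,5R,9R,10R)-labda-7,13E-diene-2,15-diyl diacetate (CNP0314870.1), via lithium alkoxide 13 (not isolated)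
Conditions: LiBH(s-Bu)3, THF, −78 °C; then Ac2O, DMAP, pyridine, −78 °C to rt
Reagents that add atoms: acetic anhydride, CC(=O)OC(C)=O
Why: Substrate-controlled hydride reduction followed by in situ O-acylation: the bulky borohydride can reach C2 only from the face opposite the syn-axial C4 and C10 methyls (equatorial attack), giving the axial 2-alkoxide (2S, cis to the C10 methyl), which is acetylated in the same flask together with any C15 alkoxide freed by acetate cleavage.

## Compound list

1 | 3-methylbut-3-en-1-ol (isoprenol) | C=C(C)CCO | starting material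
2 | 3-methylbut-3-en-1-yl N,N-diisopropylcarbamate | C=C(C)CCOC(=O)N(C(C)C)C(C)C | intermediate
3 | (2E,6E)-3,7,11-trimethyldodeca-2,6,10-trien-1-yl acetate ((E,E)-farnesyl acetate) | CC(=O)OC/C=C(\C)CC/C=C(\C)CCC=C(C)C | starting material
4 | (2E,6E,10E)-12-hydroxy-3,7,11-trimethyldodeca-2,6,10-trien-1-yl acetate | CC(=O)OC/C=C(\C)CC/C=C(\C)CC/C=C(\C)CO | intermediate
5 | (2E,6E,10E)-12-bromo-3,7,11-trimethyldodeca-2,6,10-trien-1-yl acetate | CC(=O)OC/C=C(\C)CC/C=C(\C)CC/C=C(\C)CBr | intermediate
6 | (2E,6E,10E)-3,7,11-trimethyl-12-(4,4,5,5-tetramethyl-1,3,2-dioxaborolan-2-yl)dodeca-2,6,10-trien-1-yl acetate | CC(=O)OC/C=C(\C)CC/C=C(\C)CC/C=C(\C)CB1OC(C)(C)C(C)(C)O1 | intermediate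
7 | (1S)-1-lithio-3-methylbut-3-en-1-yl N,N-diisopropylcarbamate, as its (−)-sparteine complex | [Li][C@@H](CC(C)=C)OC(=O)N(C(C)C)C(C)C | intermediate (not isolated)
8 | lithium [(1S)-1-(N,N-diisopropylcarbamoyloxy)-3-methylbut-3-en-1-yl][(2E,6E,10E)-12-acetoxy-2,6,10-trimethyldodeca-2,6,10-trien-1-yl](pinacolato)borate | [Li+].CC(=O)OC/C=C(\C)CC/C=C(\C)CC/C=C(\C)C[B-]1(OC(C)(C)C(C)(C)O1)[C@@H](CC(C)=C)OC(=O)N(C(C)C)C(C)C | intermediate (not isolated)
9 | (2E,6E,10E,13R)-3,7,11,15-tetramethyl-13-(4,4,5,5-tetramethyl-1,3,2-dioxaborolan-2-yl)hexadeca-2,6,10,15-tetraen-1-yl acetate | CC(=O)OC/C=C(\C)CC/C=C(\C)CC/C=C(\C)C[C@H](B1OC(C)(C)C(C)(C)O1)CC(C)=C | intermediate (not isolated)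
10 | (2E,6E,10E,13R)-13-hydroxy-3,7,11,15-tetramethylhexadeca-2,6,10,15-tetraen-1-yl acetate | CC(=O)OC/C=C(\C)CC/C=C(\C)CC/C=C(\C)C[C@H](O)CC(C)=C | intermediate
11 | (2R,5R,9R,10R)-2-hydroxylabda-7,13E-dien-15-yl acetate (2-OH equatorial) | CC(=O)OC/C=C(\C)CC[C@@H]1C(C)=CC[C@@H]2C(C)(C)C[C@@H](O)C[C@@]12C | intermediate
12 | (5R,9R,10R)-2-oxolabda-7,13E-dien-15-yl acetate | CC(=O)OC/C=C(\C)CC[C@@H]1C(C)=CC[C@@H]2C(C)(C)CC(=O)C[C@@]12C | intermediate
13 | lithium (2S,5R,9R,10R)-15-acetoxylabda-7,13E-dien-2-olate (axial alkoxide) | [Li+].CC(=O)OC/C=C(\C)CC[C@@H]1C(C)=CC[C@@H]2C(C)(C)C[C@H]([O-])C[C@@]12C | intermediate (not isolated)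
14 | (2S,5R,9R,10R)-labda-7,13E-diene-2,15-diyl diacetate; (2E)-5-[(1R,4aR,7S,8aR)-7-acetoxy-2,5,5,8a-tetramethyl-1,4,4a,5,6,7,8,8a-octahydronaphthalen-1-yl]-3-methylpent-2-en-1-yl acetate | CC(=O)OC/C=C(\C)CC[C@@H]1C(C)=CC[C@@H]2C(C)(C)C[C@H](OC(C)=O)C[C@@]12C | target

## Step count and risks

Total step count: 8. Longest linear sequence: 7 steps (3 to 14, steps 2–8).

Steps most likely to fail:

Step 6. The cascade may end in mixtures of 7-ene, 8(17)-ene and 8-ene, may run on into a third ring through the C13 alkene, and the small free hydroxyl may relay imperfectly. The fallback sets out from 10 and comes back at 11, replacing the radical cascade by an electrophile-triggered cationic bicyclisation. Hg(OTf)2 with N,N-dimethylaniline in MeNO2 at −20 °C mercurates the terminal 1,1-disubstituted alkene at its CH2 end. The C4 cation is taken up by the two trisubstituted alkenes through the same chair–chair fold (hydroxyl equatorial), and the amine removes H-7; the acetoxy-deactivated C13 alkene should not attack a cation. Aqueous NaCl gives the alkylmercury chloride F1. NaBH4 in DMF at 0 °C then replaces mercury by hydrogen, turning the CH2HgCl group into the second C4 methyl and giving 11.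

Step 5. The 1,2-shift of an allyl group in boronate complex 8 may be sluggish or reversible, the enantiomer ratio may erode, and the acetate may be attacked. The fallback sets out from bromide 5 (with carbamate 2) and comes back at 10 without boron. The same sparteine-complexed lithiated carbamate 7 is alkylated directly by 5 (SN2 at the primary allylic carbon, retention at the carbanion, inverse addition at −78 °C) to give the carbamate F2. LiAlH4 in THF at reflux removes both the carbamoyl and the acetyl group to give the diol F3. Ac2O in pyridine at 0 °C then acetylates only the primary allylic hydroxyl, giving 10.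

Step 4. Zerovalent palladium may also ionise the C1 allylic acetate, 5 may homocouple with 6, and 6 may be lost on silica.

## Further compounds

F1 | step 6 | (2S,5S,9R,10S)-2-hydroxy-4-(chloromercuriomethyl)labda-7,13E-dien-15-yl acetate, i.e. 11 with one C4 methyl as CH2HgCl (either C4 epimer; both converge) | CC(=O)OC/C=C(\C)CC[C@@H]1C(C)=CC[C@@H]2C(C)(C[Hg]Cl)C[C@@H](O)C[C@@]12C
F2 | step 5 | (2E,6E,10E,13R)-13-(N,N-diisopropylcarbamoyloxy)-3,7,11,15-tetramethylhexadeca-2,6,10,15-tetraen-1-yl acetate | CC(=O)OC/C=C(\C)CC/C=C(\C)CC/C=C(\C)C[C@H](OC(=O)N(C(C)C)C(C)C)CC(C)=C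
F3 | step 5 | (2E,6E,10E,13R)-3,7,11,15-tetramethylhexadeca-2,6,10,15-tetraene-1,13-diol | OC/C=C(\C)CC/C=C(\C)CC/C=C(\C)C[C@H](O)CC(C)=C
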